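**Plan**

- Retrosynthetic cuts, in order: the phenol O–Si bond and C5–H (from C5–I); the lactone O–C4 bond; both peroxide C–O bonds (C3–O and C6–O, removing O2); the C4–C5 bond of the diene so revealed; the C6–CH3 bond and the aryl–C15 bond.
- Enabling feature: in the 1,2-dioxane ring the peroxide oxygens sit on C3 and C6, which are 1,4-related through C4 and C5. The ring is therefore the dioxygen adduct of a diene with double bonds C3=C4 and C5=C6, and the C4=C5 alkene left behind lies γ,δ to the C1 carboxyl and accepts the lactone oxygen at C4.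
- Forward order: the aryl–alkyl bond first, then the diene by methylalumination and alkenyl–alkenyl Negishi coupling, then C1 raised to the acid; the 1,2-dioxane ring closes in step 8 and the γ-lactone ring in step 10.
- Stereochemistry: the 3E,5E geometry comes from syn-hydrozirconation and syn-carboalumination; the cis relation of C3 and C6 from suprafacial addition to that geometry; the absolute configuration from resolution of the racemic acid; C4 from C3 through the enforced cis ring fusion.

Key step: step 8

Remark: plakortolide numbering is used throughout (C1 lactone carbonyl, C2 methylene, C3 peroxide-bearing methine, C4 carbon bearing the lactone oxygen, C5 methylene, C6 quaternary peroxide carbon, C7–C15 chain); read this way the target is (3S,4S,6R).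
Assumption: which eluted enantiomer of the acid in step 9 is (3S,6R) is settled by X-ray analysis of its iodolactone (anomalous dispersion of iodine) or by the sign of rotation of the final product against the natural material.

**Route**

Step 1
Reactants: 1 undec-10-yn-1-ol
Product: 2 undec-10-yn-1-yl 4-methylbenzenesulfonate
Conditions: TsCl, Et3N, 4-(dimethylamino)pyridine (cat.), CH2Cl2, 0 °C to rt
Reagents that add atoms: 4-methylbenzenesulfonyl chloride (TsCl), Cc1ccc(cc1)S(=O)(=O)Cl
Why: Sulfonylation of the primary alcohol under amine base turns C15–O into a leaving group for the copper-catalysed coupling and does not touch the terminal alkyne.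

Step 2
Reactants: 2 undec-10-yn-1-yl 4-methylbenzenesulfonate; 3 (4-bromophenoxy)(tert-butyl)dimethylsilane
Product: 7 tert-butyldimethyl[4-(undec-10-yn-1-yl)phenoxy]silane, via tosylate magnesium acetylide 4 (not isolated), via arylmagnesium bromide 5 (not isolated), via coupled magnesium acetylide 6 (not isolated)
Conditions: 2, EtMgBr (1.05 equiv), THF, 0 °C to rt; then 5 (1.5 equiv, from 3 and Mg in THF), Li2CuCl4 (3 mol%), −20 °C to rt; dilute HCl quench
Reagents that add atoms: none
Why: EtMgBr first masks the acidic alkyne C–H as its magnesium acetylide, which is inert in the copper-catalysed Kochi-type coupling, so the aryl Grignard reagent displaces the primary tosylate (sp2–sp3 bond to C15) and the alkyne is returned on protonation.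

Step 3
Reactants: 8 pent-3-yn-1-ol
Product: 9 tert-butyldimethyl(pent-3-yn-1-yloxy)silane
Conditions: TBSCl, imidazole, CH2Cl2, 0 °C to rt
Reagents that add atoms: tert-butyldimethylsilyl chloride (TBSCl), CC(C)(C)[Si](C)(C)Cl
Why: Standard silylation protects the primary alcohol against the organometallic reagents of steps 4 and 5 and is later removable by acid without loss of the aryl silyl ether.

Step 4
Reactants: 9 tert-butyldimethyl(pent-3-yn-1-yloxy)silane
Product: 11 tert-butyl{[(3E)-4-iodopent-3-en-1-yl]oxy}dimethylsilane, via alkenylzirconocene chloride 10 (not isolated)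
Conditions: Cp2Zr(H)Cl (2 equiv), THF, 50 °C; then I2, THF, 0 °C
Reagents that add atoms: iodine (I2), I-I
Why: Hydrozirconation adds Zr–H syn across the internal alkyne and, with excess reagent under equilibrating conditions, settles zirconium on the less hindered methyl-bearing carbon, so iodinolysis with retention should give the E iodoalkene that carries C1–C4 with the C4 methyl group (a minor regioisomer would be removed by chromatography).

Step 5
Reactants: 7 tert-butyldimethyl[4-(undec-10-yn-1-yl)phenoxy]silane; 11 tert-butyl{[(3E)-4-iodopent-3-en-1-yl]oxy}dimethylsilane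
Product: 13 (3E,5E)-1-(tert-butyldimethylsilyloxy)-15-[4-(tert-butyldimethylsilyloxy)phenyl]-4,6-dimethylpentadeca-3,5-diene, via alkenyldimethylalane 12 (not isolated)
Conditions: 7, Me3Al (2 equiv), Cp2ZrCl2 (0.25 equiv), CH2Cl2, 0 °C to rt; volatiles removed; then 11 (1.1 equiv), ZnCl2 (0.2 equiv), Pd(PPh3)4 (5 mol%), THF, rt
Reagents that add atoms: trimethylaluminium (Me3Al), C[Al](C)C
Why: Zirconium-catalysed Negishi carboalumination delivers methyl and aluminium syn to the terminal alkyne with aluminium at the terminus, and the zinc-assisted, palladium-catalysed Negishi coupling of this alkenylalane with the alkenyl iodide forms the C4–C5 bond with retention at both sp2 carbons, which fixes the 3E,5E diene.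

Step 6
Reactants: 13 (3E,5E)-1-(tert-butyldimethylsilyloxy)-15-[4-(tert-butyldimethylsilyloxy)phenyl]-4,6-dimethylpentadeca-3,5-diene
Product: 14 (3E,5E)-15-[4-(tert-butyldimethylsilyloxy)phenyl]-4,6-dimethylpentadeca-3,5-dien-1-ol
Conditions: camphorsulfonic acid (0.1 equiv), MeOH/CH2Cl2 (1:1), 0 °C
Reagents that add atoms: none
Why: Acid-catalysed methanolysis cleaves a primary alkyl silyl ether far faster than an aryl silyl ether, so only the C1 hydroxyl is freed and the phenol stays protected.

Step 7
Reactants: 14 (3E,5E)-15-[4-(tert-butyldimethylsilyloxy)phenyl]-4,6-dimethylpentadeca-3,5-dien-1-ol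
Product: 16 (3E,5E)-15-[4-(tert-butyldimethylsilyloxy)phenyl]-4,6-dimethylpentadeca-3,5-dienoic acid, via dienal 15 (not isolated)
Conditions: TEMPO (2,2,6,6-tetramethylpiperidin-1-oxyl, 0.2 equiv), PhI(OAc)2 (2.5 equiv), MeCN/pH 7 phosphate buffer, 0 °C to rt
Reagents that add atoms: water, O
Why: Oxoammonium (TEMPO) oxidation with PhI(OAc)2 as terminal oxidant takes the primary alcohol through the aldehyde and its hydrate to the acid in one flask under near-neutral conditions, which should leave the skipped diene out of conjugation and the aryl silyl ether intact.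

Step 8
Reactants: 16 (3E,5E)-15-[4-(tert-butyldimethylsilyloxy)phenyl]-4,6-dimethylpentadeca-3,5-dienoic acid
Product: 17 racemic 2-[(3S*,6R*)-6-{9-[4-(tert-butyldimethylsilyloxy)phenyl]nonyl}-4,6-dimethyl-3,6-dihydro-1,2-dioxin-3-yl]acetic acid
Conditions: O2, tetraphenylporphyrin (1 mol%), CH2Cl2, −30 °C, visible light (white LED)
Reagents that add atoms: dioxygen (used as singlet oxygen), O=O
Why: Sensitised excitation by tetraphenylporphyrin gives singlet oxygen, which adds as the 2π partner across C3 and C6 of the cisoid diene in a concerted, suprafacial [4+2] cycloaddition, the oxygen counterpart of a Diels–Alder reaction and the standard entry to 3,6-dihydro-1,2-dioxines from 1,3-dienes. The six-membered peroxide ring closes by this cycloaddition, both C–O bonds forming in one event and the new C4=C5 alkene ending up where the lactone oxygen is needed in step 10. C3 and C6 become stereocentres whose relative configuration is fixed by the 3E,5E geometry together with suprafacial delivery, so the two outside groups (the carboxymethyl arm on C3 and the long chain on C6) should end cis as in the target, while the absolute sense is not controlled and the product is racemic. The step needs cycloaddition to win over ene hydroperoxidation at the allylic methyl and methylene groups; the C4 methyl group clashes with the cis methyl on C6 in the transoid conformer and so biases the diene toward the reactive cisoid shape, and a cold aprotic medium is chosen to favour the concerted channel. The free acid rather than an ester is used because a carboxylate is not readily enolised, which guards the C3 peroxide against β-elimination here and later.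

Step 9
Reactants: 17 racemic 2-[(3S*,6R*)-6-{9-[4-(tert-butyldimethylsilyloxy)phenyl]nonyl}-4,6-dimethyl-3,6-dihydro-1,2-dioxin-3-yl]acetic acid
Product: 18 2-[(3S,6R)-6-{9-[4-(tert-butyldimethylsilyloxy)phenyl]nonyl}-4,6-dimethyl-3,6-dihydro-1,2-dioxin-3-yl]acetic acid
Conditions: preparative HPLC, amylose tris(3,5-dimethylphenylcarbamate) chiral stationary phase, hexane/i-PrOH/CF3CO2H (0.1%), rt
Reagents that add atoms: none
Why: The enantiomers of the rigid, cis-disubstituted ring acid are separated by chromatography on a polysaccharide chiral stationary phase (chromatographic resolution), and the (3S,6R) antipode is carried on.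

Step 10
Reactants: 18 2-[(3S,6R)-6-{9-[4-(tert-butyldimethylsilyloxy)phenyl]nonyl}-4,6-dimethyl-3,6-dihydro-1,2-dioxin-3-yl]acetic acid
Product: 19 (3S,4R,5S,6R)-5-iodo-O-(tert-butyldimethylsilyl)plakortolide F (cis-fused γ-lactone on the 1,2-dioxane, iodine on C5 trans to the lactone oxygen; the C4 descriptor differs from the target only because iodine raises the priority of C5)
Conditions: I2 (3 equiv), NaHCO3, MeCN/H2O, 0 °C, dark
Reagents that add atoms: iodine (I2), I-I
Why: Iodolactonisation: the iodonium ion on C4=C5 is opened by the carboxylate at the more substituted C4 in a 5-exo sense and anti to iodine, and because the two-atom tether from C3 can only reach the face of C4 cis to itself, the γ-lactone is cis-fused and C4 is set from C3, with the C5 iodide trans to the lactone oxygen.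

Step 11
Reactants: 19 (3S,4R,5S,6R)-5-iodo-O-(tert-butyldimethylsilyl)plakortolide F
Product: 20 (3S,4S,6R)-O-(tert-butyldimethylsilyl)plakortolide F
Conditions: Bu3SnH (2 equiv, concentrated), azobisisobutyronitrile (cat.), toluene, 70 °C
Reagents that add atoms: none
Why: Radical-chain tin hydride dehalogenation: Bu3Sn• abstracts iodine much faster than it attacks a dialkyl peroxide, and the C5 radical, held in the ring away from the collinear geometry needed to displace at the peroxide oxygen, is quenched by the concentrated hydride, so C5 becomes a methylene and no stereocentre is affected.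

Step 12
Reactants: 20 (3S,4S,6R)-O-(tert-butyldimethylsilyl)plakortolide F
Product: 21 plakortolide F, (3R,4aS,7aS)-3-[9-(4-hydroxyphenyl)nonyl]-3,4a-dimethyltetrahydro-3H-furo[3,2-c][1,2]dioxin-6(4H)-one
Conditions: Bu4NF/AcOH (1:1), THF, 0 °C
Reagents that add atoms: none
Why: Fluoride cleaves the aryl silyl ether quickly because phenoxide is a good leaving group, and the acetic acid buffer keeps the medium non-basic so the C2 protons are not removed and the C3 peroxide is not lost by β-elimination.

**Compound list**

1 | undec-10-yn-1-ol | C#CCCCCCCCCCO | starting material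
2 | undec-10-yn-1-yl 4-methylbenzenesulfonate | C#CCCCCCCCCCOS(=O)(=O)c1ccc(C)cc1 | intermediate
3 | (4-bromophenoxy)(tert-butyl)dimethylsilane | CC(C)(C)[Si](C)(C)Oc1ccc(Br)cc1 | starting material
4 | bromo[11-(4-methylbenzenesulfonyloxy)undec-1-yn-1-yl]magnesium (magnesium acetylide of 2) | Br[Mg]C#CCCCCCCCCCOS(=O)(=O)c1ccc(C)cc1 | intermediate (not isolated)
5 | bromo{4-[(tert-butyldimethylsilyl)oxy]phenyl}magnesium | Br[Mg]c1ccc(O[Si](C)(C)C(C)(C)C)cc1 | intermediate (not isolated)
6 | bromo(11-{4-[(tert-butyldimethylsilyl)oxy]phenyl}undec-1-yn-1-yl)magnesium (magnesium acetylide of 7) | Br[Mg]C#CCCCCCCCCCc1ccc(O[Si](C)(C)C(C)(C)C)cc1 | intermediate (not isolated)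
7 | tert-butyldimethyl[4-(undec-10-yn-1-yl)phenoxy]silane | C#CCCCCCCCCCc1ccc(O[Si](C)(C)C(C)(C)C)cc1 | intermediate
8 | pent-3-yn-1-ol | CC#CCCO | starting material
9 | tert-butyldimethyl(pent-3-yn-1-yloxy)silane | CC#CCCO[Si](C)(C)C(C)(C)C | intermediate
10 | chlorobis(cyclopentadienyl)[(2E)-5-(tert-butyldimethylsilyloxy)pent-2-en-2-yl]zirconium | C/C(=C\CCO[Si](C)(C)C(C)(C)C)[Zr](Cl)(C1C=CC=C1)C1C=CC=C1 | intermediate (not isolated)
11 | tert-butyl{[(3E)-4-iodopent-3-en-1-yl]oxy}dimethylsilane | I/C(C)=C/CCO[Si](C)(C)C(C)(C)C | intermediate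
12 | dimethyl[(1E)-11-{4-[(tert-butyldimethylsilyl)oxy]phenyl}-2-methylundec-1-en-1-yl]alane | C[Al](C)/C=C(\C)CCCCCCCCCc1ccc(O[Si](C)(C)C(C)(C)C)cc1 | intermediate (not isolated)
13 | (3E,5E)-1-(tert-butyldimethylsilyloxy)-15-[4-(tert-butyldimethylsilyloxy)phenyl]-4,6-dimethylpentadeca-3,5-diene | CC(C)(C)[Si](C)(C)OCC/C=C(\C)/C=C(\C)/CCCCCCCCCc1ccc(O[Si](C)(C)C(C)(C)C)cc1 | intermediate
14 | (3E,5E)-15-[4-(tert-butyldimethylsilyloxy)phenyl]-4,6-dimethylpentadeca-3,5-dien-1-ol | OCC/C=C(\C)/C=C(\C)/CCCCCCCCCc1ccc(O[Si](C)(C)C(C)(C)C)cc1 | intermediate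
15 | (3E,5E)-15-[4-(tert-butyldimethylsilyloxy)phenyl]-4,6-dimethylpentadeca-3,5-dienal | O=CC/C=C(\C)/C=C(\C)/CCCCCCCCCc1ccc(O[Si](C)(C)C(C)(C)C)cc1 | intermediate (not isolated)
16 | (3E,5E)-15-[4-(tert-butyldimethylsilyloxy)phenyl]-4,6-dimethylpentadeca-3,5-dienoic acid | OC(=O)C/C=C(\C)/C=C(\C)/CCCCCCCCCc1ccc(O[Si](C)(C)C(C)(C)C)cc1 | intermediate (key-step precursor)
17 | racemic 2-[(3S*,6R*)-6-{9-[4-(tert-butyldimethylsilyloxy)phenyl]nonyl}-4,6-dimethyl-3,6-dihydro-1,2-dioxin-3-yl]acetic acid (both enantiomers; the 3S,6R enantiomer is drawn) | C[C@@]1(CCCCCCCCCc2ccc(O[Si](C)(C)C(C)(C)C)cc2)C=C(C)[C@H](CC(O)=O)OO1 | intermediate (key-step product)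
18 | 2-[(3S,6R)-6-{9-[4-(tert-butyldimethylsilyloxy)phenyl]nonyl}-4,6-dimethyl-3,6-dihydro-1,2-dioxin-3-yl]acetic acid (single enantiomer) | C[C@@]1(CCCCCCCCCc2ccc(O[Si](C)(C)C(C)(C)C)cc2)C=C(C)[C@H](CC(O)=O)OO1 | intermediate
19 | (3S,4R,5S,6R)-5-iodo-O-(tert-butyldimethylsilyl)plakortolide F | C[C@@]1(CCCCCCCCCc2ccc(O[Si](C)(C)C(C)(C)C)cc2)[C@H]([C@]2(C)OC(=O)C[C@@H]2OO1)I | intermediate
20 | (3S,4S,6R)-O-(tert-butyldimethylsilyl)plakortolide F | C[C@@]1(CCCCCCCCCc2ccc(O[Si](C)(C)C(C)(C)C)cc2)C[C@]2(C)OC(=O)C[C@@H]2OO1 | intermediate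
21 | plakortolide F, (3S,4S,6R) in plakortolide numbering | C[C@@]1(CCCCCCCCCc2ccc(O)cc2)C[C@]2(C)OC(=O)C[C@@H]2OO1 | target

**Step count and risks**

Total step count: 12. Longest linear sequence: 10 steps (steps 1, 2, 5, 6, 7, 8, 9, 10, 11, 12, from undec-10-yn-1-ol).

Steps most likely to fail:

1. Step 8. Ene hydroperoxidation at the C4 and C6 methyl groups and at C7 may outrun the cycloaddition, because the cis methyl on C6 twists the diene out of the planar cisoid shape; the dioxine would then be a minor product. The fallback replaces singlet oxygen by ground-state dioxygen under cation-radical chain catalysis, which has no ene channel. It sets out from bis-silyl ether 13, since a free carboxyl or hydroxyl group would trap the diene cation radical. Oxygenation with O2 and catalytic (4-BrC6H4)3N SbCl6 (tris(4-bromophenyl)aminium hexachloroantimonate) in CH2Cl2 at −78 °C should give the racemic cis-dihydrodioxine bis-silyl ether F1; ring closure is stepwise here, so any trans isomer would be removed by chromatography. Camphorsulfonic acid in MeOH would then free the dioxine alcohol F2, and TEMPO/PhI(OAc)2 in buffered aqueous MeCN would oxidise it through the dioxine aldehyde F3 to acid 17, where the route is rejoined.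

2. Step 7. The intermediate β,γ-unsaturated aldehyde may slide into conjugation with the diene, or the electron-rich diene may be attacked by the oxoammonium salt, so that isomerised or degraded acid results. The fallback brings C1 in at the acid oxidation level before the diene exists. It sets out from iodide 11: camphorsulfonic acid in MeOH gives (E)-4-iodopent-3-en-1-ol F4, and Jones oxidation (CrO3, H2SO4, acetone, 0 °C) takes it through (E)-4-iodopent-3-enal F5 to (E)-4-iodopent-3-enoic acid F6. Me3SiCHN2 in MeOH/toluene gives methyl (E)-4-iodopent-3-enoate F7, which is coupled with alane 12 under the conditions of step 5 to give methyl (3E,5E)-15-[4-(tert-butyldimethylsilyloxy)phenyl]-4,6-dimethylpentadeca-3,5-dienoate F8. Hydrolysis with Me3SnOH in 1,2-dichloroethane (or LiOH at 0 °C) then gives acid 16, where the route is rejoined.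

3. Step 9. The enantiomers of the free acid may not separate to baseline (tailing of the acid, small selectivity), so that throughput or enantiopurity is insufficient. The fallback is a covalent resolution in which the next reaction also removes the auxiliary. It sets out from racemic acid 17: coupling with (S)-1-phenylethylamine (EDC·HCl, HOBt, CH2Cl2, 0 °C, acid pre-activated to limit exposure of the peroxide to free amine) gives two diastereomeric amides, the (3S,6R)-N-[(1S)-1-phenylethyl]amide F9 and the (3R,6S)-N-[(1S)-1-phenylethyl]amide F10, to be separated on silica gel. Treating F9 with I2 in THF/H2O should cyclise through the amide oxygen, and hydrolysis of the resulting iminolactone releases the amine and gives iodolactone 19 directly, where the route is rejoined.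

**Further compounds**

F1 | step 8 | racemic tert-butyl{2-[(3S*,6R*)-6-{9-[4-(tert-butyldimethylsilyloxy)phenyl]nonyl}-4,6-dimethyl-3,6-dihydro-1,2-dioxin-3-yl]ethoxy}dimethylsilane | C[C@@]1(CCCCCCCCCc2ccc(O[Si](C)(C)C(C)(C)C)cc2)C=C(C)[C@H](CCO[Si](C)(C)C(C)(C)C)OO1
F2 | step 8 | racemic 2-[(3S*,6R*)-6-{9-[4-(tert-butyldimethylsilyloxy)phenyl]nonyl}-4,6-dimethyl-3,6-dihydro-1,2-dioxin-3-yl]ethanol | C[C@@]1(CCCCCCCCCc2ccc(O[Si](C)(C)C(C)(C)C)cc2)C=C(C)[C@H](CCO)OO1
F3 | step 8 | racemic 2-[(3S*,6R*)-6-{9-[4-(tert-butyldimethylsilyloxy)phenyl]nonyl}-4,6-dimethyl-3,6-dihydro-1,2-dioxin-3-yl]acetaldehyde | C[C@@]1(CCCCCCCCCc2ccc(O[Si](C)(C)C(C)(C)C)cc2)C=C(C)[C@H](CC=O)OO1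
F4 | step 7 | (E)-4-iodopent-3-en-1-ol | I/C(C)=C/CCO
F5 | step 7 | (E)-4-iodopent-3-enal | I/C(C)=C/CC=O
F6 | step 7 | (E)-4-iodopent-3-enoic acid | I/C(C)=C/CC(=O)O
F7 | step 7 | methyl (E)-4-iodopent-3-enoate | I/C(C)=C/CC(=O)OC
F8 | step 7 | methyl (3E,5E)-15-[4-(tert-butyldimethylsilyloxy)phenyl]-4,6-dimethylpentadeca-3,5-dienoate | COC(=O)C/C=C(\C)/C=C(\C)/CCCCCCCCCc1ccc(O[Si](C)(C)C(C)(C)C)cc1
F9 | step 9 | N-[(1S)-1-phenylethyl]-2-[(3S,6R)-6-{9-[4-(tert-butyldimethylsilyloxy)phenyl]nonyl}-4,6-dimethyl-3,6-dihydro-1,2-dioxin-3-yl]acetamide | C[C@@]1(CCCCCCCCCc2ccc(O[Si](C)(C)C(C)(C)C)cc2)C=C(C)[C@H](CC(=O)N[C@@H](C)c2ccccc2)OO1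
F10 | step 9 | N-[(1S)-1-phenylethyl]-2-[(3R,6S)-6-{9-[4-(tert-butyldimethylsilyloxy)phenyl]nonyl}-4,6-dimethyl-3,6-dihydro-1,2-dioxin-3-yl]acetamide | C[C@]1(CCCCCCCCCc2ccc(O[Si](C)(C)C(C)(C)C)cc2)C=C(C)[C@@H](CC(=O)N[C@@H](C)c2ccccc2)OO1
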